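**Retrosynthetic overview**
1. Target 10 ⇒ flat, achiral 1-naphthol 8: C4–H and C3–H are added in one enantioselective dearomative transfer hydrogenation with a chiral Brønsted acid, and C2 is then set by equilibration.
2. 8 ⇒ 4-bromonaphthol 6 + arylboronic acid 7 (biaryl bond by Suzuki–Miyaura coupling); 6 ⇒ naphthol 5 (para-bromination).
3. 5 ⇒ aryne precursor 1 + 3,4-dimethylfuran 2 (aryne–furan Diels–Alder, then acid opening of the oxygen bridge).
4. Ring order: ring A is bought (in 1); ring B is formed in step 1 as an arene and de-aromatised in step 4; the pendant aryl ring C arrives ready-made in step 3.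

Assumption: the sense of induction of the IDPi acid cannot be predicted, so whichever enantiomer delivers the (4R) series, as judged from the first run, is used; 1, 2 and 7 are taken as purchasable.

Step 1
Reactants: 1 4,5-dimethoxy-2-(trimethylsilyl)phenyl trifluoromethanesulfonate; 2 3,4-dimethylfuran
Product: 5 6,7-dimethoxy-2,3-dimethylnaphthalen-1-ol, via 4,5-dimethoxybenzyne 3 (not isolated), via oxabenzonorbornadiene 4 (not isolated)
Conditions: CsF, MeCN, 25 °C; then HCl (4 M in dioxane), MeOH, 50 °C, argon
Reagents that add atoms: none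
Why: Fluoride-induced 1,2-elimination gives the aryne, the furan traps it in a Diels–Alder reaction, and acid opens the strained oxygen bridge to an allylic benzylic cation that loses a proton and aromatises (oxabicycle-to-1-naphthol isomerisation); the bridged intermediate is mirror-symmetric, so only one naphthol can form.

Step 2
Reactants: 5 6,7-dimethoxy-2,3-dimethylnaphthalen-1-ol
Product: 6 4-bromo-6,7-dimethoxy-2,3-dimethylnaphthalen-1-ol
Conditions: NBS (1.0 equiv), MeCN, −30 → 0 °C, dark, argon
Reagents that add atoms: N-bromosuccinimide, O=C1CCC(=O)N1Br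
Why: Electrophilic aromatic bromination goes para to the free naphthol OH, the only open position of ring B (C2 carries a methyl group) and far more activated than C5 or C8 of ring A.

Step 3
Reactants: 6 4-bromo-6,7-dimethoxy-2,3-dimethylnaphthalen-1-ol; 7 (3-hydroxy-4-methoxyphenyl)boronic acid
Product: 8 4-(3-hydroxy-4-methoxyphenyl)-6,7-dimethoxy-2,3-dimethylnaphthalen-1-ol
Conditions: Pd(OAc)2 (3 mol %), SPhos (6 mol %), K3PO4, toluene/H2O 10:1, 80 °C, argon
Reagents that add atoms: none
Why: Suzuki–Miyaura coupling with a dialkylbiarylphosphine ligand copes with the electron-rich bromide flanked by the C3 methyl and the peri hydrogen, and both free phenols are tolerated as phenoxides; 8 has no ortho substituent on ring C, so it is achiral.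

Step 4
Reactants: 8 4-(3-hydroxy-4-methoxyphenyl)-6,7-dimethoxy-2,3-dimethylnaphthalen-1-ol
Product: 10 (2S,3R,4R)-4-(3-hydroxy-4-methoxyphenyl)-6,7-dimethoxy-2,3-dimethyl-3,4-dihydronaphthalen-1(2H)-one, via enol 9 (not isolated)
Conditions: IDPi (enantiomer chosen for the 4R configuration; imidodiphosphorimidate acid from two BINOL units of the same hand, 3,3'-aryl = 3,5-(CF3)2C6H3, N-triflyl core; 5 mol %), 1,3,5-trimethylcyclohexa-1,4-diene (2 equiv), CHCl3, −20 °C, argon; then K2CO3, MeOH, 25 °C
Reagents that add atoms: none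
Why: Proposed new method: the strongly acidic, confined IDPi reversibly protonates the electron-rich naphthol at C4 (para to OH) to a hydroxyallyl cation that is stabilised by the OH group and the 6-methoxy ring A and is held in the chiral anion by an O–H···anion hydrogen bond, so the two C4-epimeric ion pairs interconvert through 8 and only the (4R) pair is reduced quickly (Curtin–Hammett), the diene giving hydride to C3 anti to the pseudo-axial C4 aryl group (hence 3,4-cis, 3R) and the mesitylenium ion returning the proton to the catalyst, after which enol 9 ketonises and K2CO3/MeOH equilibrates C2 to the diequatorial 2,3-trans (2S) ketone; the closest known reactions are achiral strong-Brønsted-acid-catalysed ionic transfer hydrogenation of alkenes and imines with cyclohexa-1,4-dienes, superacid ionic hydrogenation of naphthols to tetralones through their C-protonated keto forms, and chiral-acid/Hantzsch-ester transfer hydrogenation of quinolines.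

**Compound list**
1 | 4,5-dimethoxy-2-(trimethylsilyl)phenyl trifluoromethanesulfonate | COc1cc(OS(=O)(=O)C(F)(F)F)c(cc1OC)[Si](C)(C)C | starting material
2 | 3,4-dimethylfuran | Cc1cocc1C | starting material
3 | 4,5-dimethoxybenzyne (1,2-didehydro-4,5-dimethoxybenzene) | COC1=CC#CC=C1OC | intermediate
4 | meso-(1R,4S)-6,7-dimethoxy-2,3-dimethyl-1,4-dihydro-1,4-epoxynaphthalene | CC1=C(C)[C@@H]2O[C@H]1c1cc(OC)c(OC)cc12 | intermediate
5 | 6,7-dimethoxy-2,3-dimethylnaphthalen-1-ol | COc1cc2cc(C)c(C)c(O)c2cc1OC | intermediate
6 | 4-bromo-6,7-dimethoxy-2,3-dimethylnaphthalen-1-ol | COc1cc2c(Br)c(C)c(C)c(O)c2cc1OC | intermediate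
7 | (3-hydroxy-4-methoxyphenyl)boronic acid | COc1ccc(B(O)O)cc1O | starting material
8 | 4-(3-hydroxy-4-methoxyphenyl)-6,7-dimethoxy-2,3-dimethylnaphthalen-1-ol (achiral) | COc1ccc(-c2c(C)c(C)c(O)c3cc(OC)c(OC)cc23)cc1O | intermediate
9 | (3R,4R)-4-(3-hydroxy-4-methoxyphenyl)-6,7-dimethoxy-2,3-dimethyl-3,4-dihydronaphthalen-1-ol (enol, methyl and aryl cis) | COc1ccc([C@@H]2c3cc(OC)c(OC)cc3C(O)=C(C)[C@@H]2C)cc1O | intermediate
10 | (2S,3R,4R)-4-(3-hydroxy-4-methoxyphenyl)-6,7-dimethoxy-2,3-dimethyl-3,4-dihydronaphthalen-1(2H)-one (2,3-trans, 3,4-cis) | COc1ccc([C@@H]2c3cc(OC)c(OC)cc3C(=O)[C@@H](C)[C@@H]2C)cc1O | target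

**Totals**
Total step count: 4. Longest linear sequence: 4 steps (1 + 2 → 5 → 6 → 8 → 10).

**Steps most likely to fail**

Step 4 (the proposed new step). The catalyst may not protonate C4 enough, hydride transfer from the diene to the stabilised cation may be slow, the enantiomeric excess may be low, or hydride may attack C1 instead of C3. Fallback with known chemistry, setting out from 8 and coming back at 10: classical stoichiometric ionic hydrogenation of the naphthol through its C-protonated keto form (CF3SO3H, Et3SiH, CH2Cl2, −40 → 0 °C; then K2CO3, MeOH) gives the same 3,4-cis, 2,3-trans ketone as a racemate. This is 10 together with its mirror image (2R,3S,4S)-4-(3-hydroxy-4-methoxyphenyl)-6,7-dimethoxy-2,3-dimethyl-3,4-dihydronaphthalen-1(2H)-one F1, and the two are separated by preparative chiral-phase SFC.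

Step 3. The hindered, electron-rich and easily oxidised bromonaphthol may undergo protodebromination or quinone formation instead of coupling. Fallback, setting out from 2 and coming back at 8, with the aryl group brought in before ring B exists: 5-bromo-2-methoxyphenol is protected (MOMCl, i-Pr2NEt, CH2Cl2) as 4-bromo-1-methoxy-2-(methoxymethoxy)benzene F2. Direct C2–H arylation of 2 (3 equiv) with F2 (Pd(OAc)2, PCy3·HBF4, PivOH, K2CO3, DMAc, 110 °C) gives 2-[4-methoxy-3-(methoxymethoxy)phenyl]-3,4-dimethylfuran F3. Cycloaddition of F3 with aryne 3 generated from 1 (CsF, MeCN) gives racemic 1-[4-methoxy-3-(methoxymethoxy)phenyl]-6,7-dimethoxy-2,3-dimethyl-1,4-dihydro-1,4-epoxynaphthalene F4, which is not isolated. HCl/MeOH at 50 °C opens F4 at the aryl-bearing bridgehead (the more stabilised cation) and removes the MOM group, giving 8 directly.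

Step 2. The very electron-rich naphthol may be oxidised by NBS to the quinone or couple C4–C4' instead of being brominated. Fallback, setting out from 5 and coming back at 8, using the quinone on purpose: 5 is oxidised with PhI(OAc)2 (MeCN/H2O, 0 °C) to 6,7-dimethoxy-2,3-dimethylnaphthalene-1,4-dione F5. The aryllithium made from 5-bromo-2-methoxyphenol (NaH, then t-BuLi, THF, −78 °C) adds to one of the two equivalent carbonyl groups and gives racemic 4-hydroxy-4-(3-hydroxy-4-methoxyphenyl)-6,7-dimethoxy-2,3-dimethylnaphthalen-1(4H)-one F6. Reductive aromatisation of this quinol with SnCl2·2H2O/HCl (THF, 25 °C) gives 8 without passing through 6.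

**Further compounds**
F1 | step 4 | (2R,3S,4S)-4-(3-hydroxy-4-methoxyphenyl)-6,7-dimethoxy-2,3-dimethyl-3,4-dihydronaphthalen-1(2H)-one (enantiomer of 10) | COc1ccc([C@H]2c3cc(OC)c(OC)cc3C(=O)[C@H](C)[C@H]2C)cc1O
F2 | step 3 | 4-bromo-1-methoxy-2-(methoxymethoxy)benzene | COCOc1cc(Br)ccc1OC
F3 | step 3 | 2-[4-methoxy-3-(methoxymethoxy)phenyl]-3,4-dimethylfuran | COCOc1cc(-c2occ(C)c2C)ccc1OC
F4 | step 3 | 1-[4-methoxy-3-(methoxymethoxy)phenyl]-6,7-dimethoxy-2,3-dimethyl-1,4-dihydro-1,4-epoxynaphthalene (racemic, one enantiomer drawn) | CC1=C(C)[C@]2(c3ccc(OC)c(OCOC)c3)O[C@H]1c1cc(OC)c(OC)cc12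
F5 | step 2 | 6,7-dimethoxy-2,3-dimethylnaphthalene-1,4-dione | COc1cc2c(cc1OC)C(=O)C(C)=C(C)C2=O
F6 | step 2 | 4-hydroxy-4-(3-hydroxy-4-methoxyphenyl)-6,7-dimethoxy-2,3-dimethylnaphthalen-1(4H)-one (racemic, one enantiomer drawn) | COc1ccc([C@@]2(O)C(C)=C(C)C(=O)c3cc(OC)c(OC)cc32)cc1O
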